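**Plan**
- Retrosynthesis: the acetate, the C17 oxygen and the C3 carbinol (from a 3-ketone) come off first. Ring A is then cut at C1–C2 and C3–C4 (labdane locants), which releases a two-carbon vinyl unit and leaves a ring-B cyclohexene carrying a neopentyl iodide (C1 on C10) and a tertiary pinacol boronate (C4 on C5). The C9–C11 bond and the two C10 substituents are cut last, back to (R)-carvone and a C5 bromide from the (R)-3-methylglutarate half ester.
- Forward: ring B is carvone. C10 is methylated and hydroxymethylated, the isopropenyl group is hydrochlorinated, the side chain is joined at C9, the boronate and iodide are installed, and ring A is closed last. Oxidation-level adjustments finish the route.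
- Enabling feature: in ring A the oxygen-bearing C3 lies between quaternary C4 and the C2–C1 ethylene that ends on quaternary C10. A C3–B bond (later C3–O) next to C4 is what a shift of C4 from boron to a vinyl carbon produces, and C1 on C10 gives a nickel alkyl with no β-hydrogen.
- Stereochemistry: C5 from (R)-carvone; C10 by enolate addition anti to the C5 substituent; C9 by suprafacial hydrogen delivery from an allylic diazene; C13 from the chiral pool; C3 by hydride reduction of the 3-ketone, on which both C3 epimers from the annulation converge.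

Key step: step 15

Remark: labdane locants are used throughout (ring A = C1–C5, C10; ring B = C5–C10; C17 on C8; C20 on C10; side chain C11–C16). The SMILES is read as the normal labdane series (5α-H, 9α-H, 10β-CH3, 3β-OH, 13R). R* stands for the (3R)-4-(1,3-dioxolan-2-yl)-3-methylbutyl chain. Vinyllithium is assumed to be made in the flask from tetravinyltin and n-BuLi.

Step 1
Reactants: 1 methyl hydrogen (R)-3-methylglutarate
Product: 2 methyl (R)-5-hydroxy-3-methylpentanoate
Conditions: BH3·SMe2, THF, 0 °C to rt; MeOH quench
Reagents that add atoms: none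
Why: Chemoselective borane reduction of a carboxylic acid in the presence of an ester (via the acyloxyborane); the stereocentre is not involved.

Step 2
Reactants: 2 methyl (R)-5-hydroxy-3-methylpentanoate
Product: 3 methyl (S)-5-bromo-3-methylpentanoate
Conditions: CBr4, PPh3, CH2Cl2, 0 °C
Reagents that add atoms: carbon tetrabromide, BrC(Br)(Br)Br
Why: Appel bromination, an SN2 displacement of the alkoxyphosphonium at an unhindered primary carbon; the descriptor changes only through the priority rules.

Step 3
Reactants: 3 methyl (S)-5-bromo-3-methylpentanoate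
Product: 4 (S)-5-bromo-3-methylpentanal
Conditions: iBu2AlH (1.05 equiv), CH2Cl2, −78 °C; aq potassium sodium tartrate
Reagents that add atoms: none
Why: Partial reduction of a methyl ester by iBu2AlH, whose tetrahedral aluminium hemiacetal survives at −78 °C and gives the aldehyde on work-up; the primary bromide is inert.

Step 4
Reactants: 4 (S)-5-bromo-3-methylpentanal
Product: 5 2-[(2S)-4-bromo-2-methylbutyl]-1,3-dioxolane
Conditions: ethylene glycol, p-TsOH (cat.), benzene, reflux, Dean–Stark trap
Reagents that add atoms: ethylene glycol, OCCO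
Why: Acid-catalysed acetalisation with azeotropic removal of water stores C15 at the aldehyde level in a form that tolerates magnesium, organometallics, fluoride and base.

Step 5
Reactants: 6 (R)-(−)-carvone
Product: 8 6-methylcarvone (C6 epimers), via lithium enolate 7 (not isolated)
Conditions: LiN(iPr)2, THF, −78 °C; MeI, −78 to 0 °C
Reagents that add atoms: iodomethane, CI
Why: Kinetic α′-deprotonation gives the cross-conjugated enolate and C-alkylation installs the future C20 methyl (enolate alkylation); the new centre forms as a mixture and is planarised again in step 6.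

Step 6
Reactants: 8 6-methylcarvone (C6 epimers)
Product: 11 silyloxymethyl ketone (10β-CH3 10α-CH2OTBS), via lithium enolate 9 (not isolated), via lithium aldolate 10 (not isolated)
Conditions: LiN(iPr)2, THF, −78 °C; CH2O (gas, from cracked paraformaldehyde), −78 °C; TBSOTf, −78 to 0 °C
Reagents that add atoms: formaldehyde, C=O; tert-butyldimethylsilyl trifluoromethanesulfonate, CC(C)(C)[Si](C)(C)OS(=O)(=O)C(F)(F)F
Why: Aldol addition of the tetrasubstituted α′-enolate to formaldehyde on the face anti to the neighbouring isopropenyl group sets the quaternary C10 with CH2O trans and CH3 cis to the C5 substituent (substrate control, as in the sequential alkylations of carvone), and silylation of the aldolate in the flask blocks retro-aldol.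

Step 7
Reactants: 11 silyloxymethyl ketone
Product: 12 tertiary chloride (5β-CMe2Cl)
Conditions: Co(BF4)2·6H2O (cat.), potassium N-(3,5-di-tert-butylsalicylidene)-2,2-diphenylglycinate ligand (cat.), t-BuOOH (cat.), PhSiH3, TsCl, EtOH, rt
Reagents that add atoms: p-toluenesulfonyl chloride, Cc1ccc(cc1)S(=O)(=O)Cl
Why: Markovnikov hydrochlorination by metal-hydride hydrogen-atom transfer: a cobalt hydride gives the tertiary radical from the 1,1-disubstituted alkene, which abstracts chlorine from TsCl, while the conjugated and trisubstituted enone alkene does not react (as in Mukaiyama-type hydrofunctionalisations of carvone).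

Step 8
Reactants: 12 tertiary chloride; 5 2-[(2S)-4-bromo-2-methylbutyl]-1,3-dioxolane
Product: 14 tertiary allylic alcohol (C9 epimers), via Grignard reagent 13 (not isolated)
Conditions: 5, Mg, THF, rt; anhydrous CeCl3, THF, −78 °C; then 12, −78 to 0 °C; aq NH4Cl
Reagents that add atoms: none
Why: CeCl3-promoted 1,2-addition of a primary Grignard reagent to a hindered α-quaternary enone (suppressing enolisation, reduction and conjugate addition); the carbinol centre forms as a mixture that is removed in step 9, and the tertiary chloride and acetal are inert at −78 °C.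

Step 9
Reactants: 14 tertiary allylic alcohol (C9 epimers)
Product: 15 transposed enone (C7 ketone, C8=C9)
Conditions: (C5H5NH)CrO3Cl, NaOAc, 4 Å molecular sieves, CH2Cl2, rt
Reagents that add atoms: pyridinium chlorochromate, [O-][Cr](=O)(=O)Cl.c1cc[nH+]cc1
Why: Babler–Dauben oxidative transposition: the tertiary allylic chromate ester undergoes a [3,3] shift to C7 and is oxidised to the ketone, which places the alkene at C8=C9 with the side chain on C9.

Step 10
Reactants: 15 transposed enone
Product: 16 allylic alcohol (7β-OH)
Conditions: NaBH4, CeCl3·7H2O, MeOH, −78 to 0 °C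
Reagents that add atoms: none
Why: Luche 1,2-reduction in which hydride adds axially from the α face to give the pseudo-equatorial 7β-alcohol (substrate control); a minor 7α-epimer would be separated because it would lead to the C9 epimer.

Step 11
Reactants: 16 allylic alcohol (7β-OH)
Product: 19 ring-B alkene (C7=C8, 9α-H), via sulfonylhydrazine 17 (not isolated), via allylic diazene 18 (not isolated)
Conditions: 2-nitrobenzenesulfonylhydrazide, PPh3, DEAD, N-methylmorpholine, −30 °C to rt
Reagents that add atoms: none
Why: Reductive 1,3-transposition of an allylic alcohol: Mitsunobu displacement with inversion gives the 7α-sulfonylhydrazine, loss of sulfinic acid gives the 7α-diazene, and its retro-ene loss of N2 delivers hydrogen suprafacially to the α face of C9, which sets C9 (α-H, β side chain) and places the alkene at C7=C8.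

Step 12
Reactants: 19 ring-B alkene (tertiary chloride)
Product: 20 tertiary pinacol boronate
Conditions: MnBr2 (cat.), TMEDA, B2pin2, EtMgBr, DME, 0 °C to rt
Reagents that add atoms: bis(pinacolato)diboron, CC1(C)OB(OC1(C)C)B1OC(C)(C)C(C)(C)O1
Why: Manganese-catalysed borylation of an unactivated tertiary alkyl chloride with B2pin2 by way of the C4 radical (radical cross-coupling; C4 is not stereogenic), compatible with the acetal, silyl ether and alkene.

Step 13
Reactants: 20 tertiary pinacol boronate
Product: 21 neopentyl alcohol (10α-CH2OH)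
Conditions: Bu4NF, THF, 0 to 40 °C
Reagents that add atoms: none
Why: Fluoride-induced cleavage of the neopentyl silyl ether; the acetal and the tertiary boronate are stable to Bu4NF.

Step 14
Reactants: 21 neopentyl alcohol
Product: 22 neopentyl iodide (10α-CH2I)
Conditions: PPh3, I2, imidazole, toluene, 80 °C
Reagents that add atoms: iodine, II
Why: Appel-type iodination in which iodide displaces the alkoxyphosphonium at the neopentyl C1 on heating; elimination is impossible because C10 carries no hydrogen.

Step 15
Reactants: 22 neopentyl iodide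
Product: 24 bicyclic C3 boronate (C3 epimers), via vinyl boronate complex 23 (not isolated)
Conditions: vinyllithium (from Sn(CH=CH2)4 and n-BuLi), THF, −78 to 0 °C; then NiBr2·glyme (10 mol %), (S,S)-iPr-Pybox (12 mol %), THF/DMSO, rt
Reagents that add atoms: vinyllithium, [Li]C=C
Why: Proposed new method: vinyllithium adds to boron to give the vinyl boronate 23, low-valent nickel abstracts iodine from C1 and captures the neopentyl radical as a C1–Ni species that cannot β-hydride eliminate (C10 is quaternary), the tethered borate alkene binds to nickel, C4 migrates from boron to the boron-bearing vinyl carbon (C3) anti to nickel while the terminal vinyl carbon (C2) bonds to nickel, and C(sp3)–C(sp3) reductive elimination forms C1–C2. The closest known reaction types are the nickel-catalysed conjunctive cross-coupling of vinylboron ate complexes with unactivated primary alkyl iodides, which is intermolecular, and the Zweifel olefination of tertiary boronic esters, which shows that a tertiary group takes part in this 1,2-shift; what is new is the ring-forming, intramolecular use with a tertiary migrating group. Ring A closes as a formal [4+2] annulation of the C1–C10–C5–C4 unit with C2=C3, by reductive elimination from a seven-membered nickelacycle (Ni, C1, C10, C5, C4, C3, C2) after the ring-contracting boron-to-carbon shift (in a free-radical variant, 7-endo-trig addition of the C1 radical to C2, oxidation and the same shift). The only new stereocentre is C3, for which a chair-like closure should place B(pin) equatorial, but its configuration is not relied on because both epimers are funnelled through the C3 ketone (step 17) and C3 is set in step 19; C4 is not stereogenic and C5, C9, C10 and C13 are not touched. The step needs regioselectivity (C1 to the terminal, C4 to the internal vinyl carbon), which is inherent because only the boron-bearing carbon can accept the migrating group, and chemoselectivity for the borate alkene over C7=C8, which the far higher nucleophilicity of the borate and the strained 4-exo or 5-endo closure onto C7=C8 secure. Lithium–iodine exchange and substitution at C1 by vinyllithium are not expected, since exchange would form the less stable alkyllithium and C1 is neopentyl.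

Step 16
Reactants: 24 bicyclic C3 boronate (C3 epimers)
Product: 26 hydroxy aldehyde (C3 epimers), via hydroxy acetal 25 (not isolated)
Conditions: 30% H2O2, 3 M NaOH, THF, 0 °C to rt; then 2 M HCl, THF, rt
Reagents that add atoms: hydrogen peroxide, OO; water, O
Why: Oxidation of the C–B bond with retention (migration of C3 from boron to oxygen in the hydroperoxide adduct) followed by acid hydrolysis of the dioxolane to the C15 aldehyde; C3 is carried as an epimer mixture.

Step 17
Reactants: 26 hydroxy aldehyde (C3 epimers)
Product: 27 methyl (13R)-3-oxolabd-7-en-15-oate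
Conditions: (C5H5NH)2Cr2O7, MeOH, DMF, rt
Reagents that add atoms: methanol, CO
Why: Pyridinium dichromate in DMF oxidises both C3 epimers to the one ketone and, through the methyl hemiacetal, the aldehyde directly to the methyl ester (chromium-based oxidative esterification).

Step 18
Reactants: 27 methyl (13R)-3-oxolabd-7-en-15-oate
Product: 28 methyl (13R)-17-hydroxy-3-oxolabd-7-en-15-oate
Conditions: SeO2 (cat.), t-BuOOH, CH2Cl2, rt
Reagents that add atoms: selenium dioxide, O=[Se]=O; tert-butyl hydroperoxide, CC(C)(C)OO
Why: Allylic oxidation with SeO2 (ene reaction then [2,3]-sigmatropic shift) at the more substituted alkene terminus C8 on its (E)-methyl group C17, which is preferred over the hindered C9–H as precedented for the C8 methyl of drim-7-enes; any C17 aldehyde from over-oxidation is reduced back in step 19.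

Step 19
Reactants: 28 methyl (13R)-17-hydroxy-3-oxolabd-7-en-15-oate
Product: 29 methyl (13R)-3β,17-dihydroxylabd-7-en-15-oate
Conditions: NaBH4, CeCl3·7H2O, MeOH, −20 °C
Reagents that add atoms: none
Why: Borohydride reduction of the 4,4-dimethyl-3-ketone by axial hydride attack from the α face, away from the axial 4β- and 10β-methyl groups, sets the equatorial 3β-alcohol (substrate control, the classical outcome for 3-oxo terpenoids), with CeCl3 ensuring 1,2-reduction of any enal; the esters are untouched.

Step 20
Reactants: 29 methyl (13R)-3β,17-dihydroxylabd-7-en-15-oate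
Product: 30 methyl (13R)-17-acetoxy-3β-hydroxylabd-7-en-15-oate (CNP0269364.1)
Conditions: AcCl (1.1 equiv), 2,4,6-collidine, CH2Cl2, −78 °C
Reagents that add atoms: acetyl chloride, CC(Cl)=O
Why: Chemoselective acylation of the unhindered primary allylic C17 alcohol in the presence of the secondary C3 alcohol flanked by the quaternary C4 (acid chloride with a hindered pyridine base at low temperature).

**Compound list**
1 | methyl hydrogen (R)-3-methylglutarate | COC(=O)C[C@H](C)CC(=O)O | starting material
2 | methyl (R)-5-hydroxy-3-methylpentanoate | COC(=O)C[C@H](C)CCO | intermediate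
3 | methyl (S)-5-bromo-3-methylpentanoate | COC(=O)C[C@H](C)CCBr | intermediate
4 | (S)-5-bromo-3-methylpentanal | O=CC[C@H](C)CCBr | intermediate
5 | 2-[(2S)-4-bromo-2-methylbutyl]-1,3-dioxolane | O1CCOC1C[C@H](C)CCBr | intermediate
6 | (R)-(−)-carvone | O=C1C(C)=CC[C@@H](C(C)=C)C1 | starting material
7 | lithium α′-enolate of carvone | [Li+].[O-]C1=C[C@H](C(C)=C)CC=C1C | intermediate
8 | (5R)-2,6-dimethyl-5-(prop-1-en-2-yl)cyclohex-2-en-1-one (6-methylcarvone, C6 epimers) | O=C1C(C)=CC[C@@H](C(C)=C)C1C | intermediate
9 | lithium α′-enolate of 6-methylcarvone | [Li+].[O-]C1=C(C)[C@H](C(C)=C)CC=C1C | intermediate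
10 | lithium aldolate (oxidomethyl trans to isopropenyl) | O=C1C(C)=CC[C@@H](C(C)=C)[C@]1(C)C[O-].[Li+] | intermediate
11 | (5S,6R)-6-[(tert-butyldimethylsilyloxy)methyl]-2,6-dimethyl-5-(prop-1-en-2-yl)cyclohex-2-en-1-one (CH2OTBS trans, CH3 cis to isopropenyl) | O=C1C(C)=CC[C@@H](C(C)=C)[C@]1(C)CO[Si](C)(C)C(C)(C)C | intermediate
12 | (5R,6R)-6-[(tert-butyldimethylsilyloxy)methyl]-5-(2-chloropropan-2-yl)-2,6-dimethylcyclohex-2-en-1-one | O=C1C(C)=CC[C@@H](C(C)(C)Cl)[C@]1(C)CO[Si](C)(C)C(C)(C)C | intermediate
13 | [(3S)-4-(1,3-dioxolan-2-yl)-3-methylbutyl]magnesium bromide | O1CCOC1C[C@H](C)CC[Mg]Br | intermediate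
14 | (5R,6R)-6-[(tert-butyldimethylsilyloxy)methyl]-5-(2-chloropropan-2-yl)-1-R*-2,6-dimethylcyclohex-2-en-1-ol (carbinol epimers) | O1CCOC1C[C@H](C)CCC2(O)C(C)=CC[C@@H](C(C)(C)Cl)[C@]2(C)CO[Si](C)(C)C(C)(C)C | intermediate
15 | ring-B enone: C7 ketone, C8=C9, 8-CH3, 9-R*, 10β-CH3, 10α-CH2OTBS, 5β-CMe2Cl (5α-H) | O1CCOC1C[C@H](C)CCC2=C(C)C(=O)C[C@@H](C(C)(C)Cl)[C@]2(C)CO[Si](C)(C)C(C)(C)C | intermediate
16 | ring-B allylic alcohol: as 15 with 7β-OH | O1CCOC1C[C@H](C)CCC2=C(C)[C@@H](O)C[C@@H](C(C)(C)Cl)[C@]2(C)CO[Si](C)(C)C(C)(C)C | intermediate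
17 | 7α-[N-amino-N-(2-nitrobenzenesulfonyl)amino] derivative of 16 | O1CCOC1C[C@H](C)CCC2=C(C)[C@H](N(N)S(=O)(=O)c3ccccc3[N+](=O)[O-])C[C@@H](C(C)(C)Cl)[C@]2(C)CO[Si](C)(C)C(C)(C)C | intermediate
18 | 7α-allylic diazene | O1CCOC1C[C@H](C)CCC2=C(C)[C@H](N=N)C[C@@H](C(C)(C)Cl)[C@]2(C)CO[Si](C)(C)C(C)(C)C | intermediate
19 | ring-B alkene: C7=C8, 8-CH3, 9β-R* (9α-H), 10β-CH3, 10α-CH2OTBS, 5β-CMe2Cl (5α-H) | O1CCOC1C[C@H](C)CC[C@H]2C(C)=CC[C@@H](C(C)(C)Cl)[C@]2(C)CO[Si](C)(C)C(C)(C)C | intermediate
20 | as 19 with 5β-CMe2B(pin) | O1CCOC1C[C@H](C)CC[C@H]2C(C)=CC[C@@H](C(C)(C)B3OC(C)(C)C(C)(C)O3)[C@]2(C)CO[Si](C)(C)C(C)(C)C | intermediate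
21 | as 20 with 10α-CH2OH | O1CCOC1C[C@H](C)CC[C@H]2C(C)=CC[C@@H](C(C)(C)B3OC(C)(C)C(C)(C)O3)[C@]2(C)CO | intermediate
22 | as 20 with 10α-CH2I | O1CCOC1C[C@H](C)CC[C@H]2C(C)=CC[C@@H](C(C)(C)B3OC(C)(C)C(C)(C)O3)[C@]2(C)CI | intermediate
23 | lithium vinyl boronate (ate complex) of 22 | [Li+].O1CCOC1C[C@H](C)CC[C@H]2C(C)=CC[C@@H](C(C)(C)[B-]3(C=C)OC(C)(C)C(C)(C)O3)[C@]2(C)CI | intermediate
24 | (13R)-15,15-(ethylenedioxy)labd-7-en-3-ylboronic acid pinacol ester (C3 epimers) | O1CCOC1C[C@H](C)CC[C@H]2C(C)=CC[C@H]3C(C)(C)C(B4OC(C)(C)C(C)(C)O4)CC[C@]23C | intermediate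
25 | (13R)-15,15-(ethylenedioxy)labd-7-en-3-ol (C3 epimers) | O1CCOC1C[C@H](C)CC[C@H]2C(C)=CC[C@H]3C(C)(C)C(O)CC[C@]23C | intermediate
26 | (13R)-3-hydroxylabd-7-en-15-al (C3 epimers) | O=CC[C@H](C)CC[C@H]1C(C)=CC[C@H]2C(C)(C)C(O)CC[C@]12C | intermediate
27 | methyl (13R)-3-oxolabd-7-en-15-oate | COC(=O)C[C@H](C)CC[C@H]1C(C)=CC[C@H]2C(C)(C)C(=O)CC[C@]12C | intermediate
28 | methyl (13R)-17-hydroxy-3-oxolabd-7-en-15-oate | COC(=O)C[C@H](C)CC[C@H]1C(CO)=CC[C@H]2C(C)(C)C(=O)CC[C@]12C | intermediate
29 | methyl (13R)-3β,17-dihydroxylabd-7-en-15-oate | COC(=O)C[C@H](C)CC[C@H]1C(CO)=CC[C@H]2C(C)(C)[C@@H](O)CC[C@]12C | intermediate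
30 | methyl (13R)-17-acetoxy-3β-hydroxylabd-7-en-15-oate | COC(=O)C[C@H](C)CC[C@H]1C(COC(C)=O)=CC[C@H]2C(C)(C)[C@@H](O)CC[C@]12C | target

Total step count: 20. Longest linear sequence: 17 steps (steps 1–4, then 8–20, from 1).

**Steps most likely to fail**

Step 15 (proposed new method). The nickel alkyl or C1 radical may be reduced to C1–H, β-hydride elimination may follow the boron shift, or intermolecular coupling may compete with ring closure. The fallback builds ring A stepwise by known reactions and sets out from 20. Addition of 1-ethoxyvinyllithium (ethyl vinyl ether, t-BuLi) to boron, then iodine and NaOMe, triggers the Zweifel-type 1,2-shift of C4 and anti-elimination to the enol ether F1. Aqueous oxalic acid hydrolyses it to the methyl ketone F2, which holds the C3–C4 bond with C2 as the ketone methyl. Bu4NF frees the C1 alcohol F3, and SO3·pyridine/DMSO/Et3N oxidation gives the keto aldehyde F4. KOH in MeOH closes ring A by intramolecular aldol condensation to the enone F5 (C1=C2). Conjugate reduction with [(Ph3P)CuH]6 gives the saturated ketone F6, and 2 M HCl frees the keto aldehyde F7. Pyridinium dichromate/MeOH/DMF, as in step 17, then comes back to the route at 27.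

Step 12. At the congested tertiary centre, loss of HCl to an alkene or reduction of the radical may outrun C–B bond formation. The fallback replaces radical catalysis by a polar sequence and sets out from 19. Reductive lithiation with lithium 4,4′-di-tert-butylbiphenylide (THF, −78 °C) gives the tertiary alkyllithium F8, which is trapped with 2-isopropoxy-4,4,5,5-tetramethyl-1,3,2-dioxaborolane to come back to the route at 20.

Step 18. Oxidation may occur at the wrong allylic position (C6 or C9), over-oxidation may dominate, or conversion may stall. The fallback moves oxygen to C17 by an allylic transposition and sets out from 27. mCPBA epoxidises C7=C8 to the epoxide F9. Cp2TiCl (trivalent titanium, from Cp2TiCl2 and Mn) opens it homolytically at C8 and, after loss of a C17 hydrogen, gives the exocyclic allylic alcohol F10. Ac2O/pyridine/DMAP gives the allylic acetate F11. PdCl2(MeCN)2 (divalent palladium) catalyses the [3,3] shift to the primary acetate with the C7=C8 alkene, the keto acetate F12. NaBH4 at −20 °C, as in step 19, then reduces the C3 ketone and the route is rejoined at 30.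

**Further compounds**
F1 | step 15 | enol ether: as 20 with 5β-CMe2–C(OEt)=CH2 | O1CCOC1C[C@H](C)CC[C@H]2C(C)=CC[C@@H](C(C)(C)C(=C)OCC)[C@]2(C)CO[Si](C)(C)C(C)(C)C
F2 | step 15 | methyl ketone: as 20 with 5β-CMe2–C(=O)CH3 | O1CCOC1C[C@H](C)CC[C@H]2C(C)=CC[C@@H](C(C)(C)C(C)=O)[C@]2(C)CO[Si](C)(C)C(C)(C)C
F3 | step 15 | C1 alcohol of F2 | O1CCOC1C[C@H](C)CC[C@H]2C(C)=CC[C@@H](C(C)(C)C(C)=O)[C@]2(C)CO
F4 | step 15 | keto aldehyde (C1 aldehyde, C3 methyl ketone) | O1CCOC1C[C@H](C)CC[C@H]2C(C)=CC[C@@H](C(C)(C)C(C)=O)[C@]2(C)C=O
F5 | step 15 | (13R)-15,15-(ethylenedioxy)labda-1,7-dien-3-one | O1CCOC1C[C@H](C)CC[C@H]2C(C)=CC[C@H]3C(C)(C)C(=O)C=C[C@]23C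
F6 | step 15 | (13R)-15,15-(ethylenedioxy)labd-7-en-3-one | O1CCOC1C[C@H](C)CC[C@H]2C(C)=CC[C@H]3C(C)(C)C(=O)CC[C@]23C
F7 | step 15 | (13R)-3-oxolabd-7-en-15-al | O=CC[C@H](C)CC[C@H]1C(C)=CC[C@H]2C(C)(C)C(=O)CC[C@]12C
F8 | step 12 | tertiary alkyllithium: as 19 with 5β-CMe2Li | O1CCOC1C[C@H](C)CC[C@H]2C(C)=CC[C@@H](C(C)(C)[Li])[C@]2(C)CO[Si](C)(C)C(C)(C)C
F9 | step 18 | methyl (13R)-7,8-epoxy-3-oxolabdan-15-oate | COC(=O)C[C@H](C)CC[C@H]1C3(C)OC3C[C@H]2C(C)(C)C(=O)CC[C@]12C
F10 | step 18 | methyl (13R)-7-hydroxy-3-oxolabd-8(17)-en-15-oate | COC(=O)C[C@H](C)CC[C@H]1C(=C)C(O)C[C@H]2C(C)(C)C(=O)CC[C@]12C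
F11 | step 18 | methyl (13R)-7-acetoxy-3-oxolabd-8(17)-en-15-oate | COC(=O)C[C@H](C)CC[C@H]1C(=C)C(OC(C)=O)C[C@H]2C(C)(C)C(=O)CC[C@]12C
F12 | step 18 | methyl (13R)-17-acetoxy-3-oxolabd-7-en-15-oate | COC(=O)C[C@H](C)CC[C@H]1C(COC(C)=O)=CC[C@H]2C(C)(C)C(=O)CC[C@]12C
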